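**Retrosynthetic overview**

1. 18 ⇒ 16: the C6=C7(CHO) enal is opened to a dialdehyde (macrocyclising aldol condensation); the 11-membered carbocycle is the last ring formed.
2. 16 ⇒ 14 + 15: the C1–O ester bond is made with inversion (Mitsunobu) on the erythro epoxy alcohol; this C–O bond formation fixes C1 and brings in the senecioate.
3. 14 ⇒ 13 ⇒ 12: the oxirane (first ring formed) comes from a Ti/D-(−)-tartrate kinetic-resolution epoxidation of a divinyl carbinol; it fixes C10 and C11 and selects the 1R epimer.
4. 12 ⇒ 8 + 11: C1–C2 by Nozaki–Hiyama–Kishi coupling; 11 by Wittig reaction on 2-hydroxytetrahydropyran.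
5. 8 ⇒ 4 ⇒ 3 ⇒ 1: cross-metathesis, lactone reduction and Takai olefination on a lactone whose quaternary C4 is set by Pd-catalysed decarboxylative allylation.

Numbering used below (ring and open-chain precursors): C1 carries the ester oxygen, C2=C3 is the E-disubstituted alkene, C4 the quaternary carbon, C5, C6=C7 (C7 carries CHO), C8, C9, C10–C11 the oxirane (C11 carries CH3 and is bonded to C1). The target is 1S,4R,10R,11S; the descriptor of C11 reads R in the free C1 alcohols and S in the C1 esters and C1 ketone, with no change in geometry.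

Assumption: in step 2 the (S)-PHOX ligand is taken to give (R)-4 by analogy with cyclic ketone and lactam enolates; if the sense is opposite, the (R)-ligand is used.

**Route**

Step 1
Reactants: 1 α-methyl-γ-butyrolactone (racemic 3-methyldihydrofuran-2(3H)-one); 2 allyl chloroformate
Product: 3 allyl 3-methyl-2-oxotetrahydrofuran-3-carboxylate (racemic)
Conditions: LiN(i-Pr)2, THF, −78 °C; then 2, −78 → 0 °C
Reagents that add atoms: none
Why: Claisen-type C-acylation of the lithium lactone enolate gives the quaternary allyl ester needed for step 2; the stereocentre formed is racemic and is erased on decarboxylation.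

Step 2
Reactants: 3 allyl 3-methyl-2-oxotetrahydrofuran-3-carboxylate
Product: 4 (R)-3-allyl-3-methyldihydrofuran-2(3H)-one
Conditions: Pd2(dba)3 (2.5 mol %), (S)-(CF3)3-t-BuPHOX (6 mol %), toluene, 30 °C
Reagents that add atoms: none
Why: Stoltz-type Pd-catalysed decarboxylative asymmetric allylic alkylation (Tsuji–Trost manifold), in which loss of CO2 gives an allyl–palladium lactone enolate and C–C coupling in the chiral P,N pocket sets the quaternary C4 as R.

Step 3
Reactants: 4 (R)-3-allyl-3-methyldihydrofuran-2(3H)-one; 5 2-methylbut-3-en-2-ol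
Product: 6 (R)-3-[(2E)-4-hydroxy-4-methylpent-2-en-1-yl]-3-methyldihydrofuran-2(3H)-one
Conditions: second-generation Grubbs catalyst (H2IMes)(PCy3)Cl2Ru=CHPh (3 mol %), 5 (5 equiv), CH2Cl2, 40 °C
Reagents that add atoms: none
Why: Olefin cross-metathesis of a terminal allyl group with the tertiary allylic alcohol is a well-precedented, strongly E-selective way to the CH2–CH=CH–C(CH3)2OH side chain, and C4 is not touched.

Step 4
Reactants: 6 (R)-3-[(2E)-4-hydroxy-4-methylpent-2-en-1-yl]-3-methyldihydrofuran-2(3H)-one
Product: 7 (3R)-3-[(2E)-4-hydroxy-4-methylpent-2-en-1-yl]-3-methyltetrahydrofuran-2-ol (lactol, anomer mixture)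
Conditions: i-Bu2AlH (2.2 equiv), CH2Cl2, −78 °C; aqueous Rochelle salt
Reagents that add atoms: none
Why: Partial hydride reduction of a lactone to the lactol, whose tetrahedral aluminate is stable at −78 °C and does not over-reduce next to the quaternary carbon.

Step 5
Reactants: 7 (3R)-3-[(2E)-4-hydroxy-4-methylpent-2-en-1-yl]-3-methyltetrahydrofuran-2-ol
Product: 8 (3R,5E)-3-[(E)-2-iodoethenyl]-3,7-dimethyloct-5-ene-1,7-diol
Conditions: CrCl2 (8 equiv), CHI3 (3 equiv), THF–dioxane, 0 °C → rt
Reagents that add atoms: iodoform, IC(I)I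
Why: Takai olefination of the open hydroxy-aldehyde tautomer of the lactol gives the E-vinyl iodide (high E selectivity with hindered aldehydes) and frees the C6 primary alcohol.

Step 6
Reactants: 9 2-hydroxytetrahydropyran; 10 2-(triphenylphosphoranylidene)propanal
Product: 11 (2E)-7-hydroxy-2-methylhept-2-enal
Conditions: toluene, 80 °C
Reagents that add atoms: none
Why: Wittig olefination of the open 5-hydroxypentanal tautomer with a stabilised ylide gives the E-trisubstituted enal (the future C10=C11 alkene with C1 as the aldehyde).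

Step 7
Reactants: 8 (3R,5E)-3-[(E)-2-iodoethenyl]-3,7-dimethyloct-5-ene-1,7-diol; 11 (2E)-7-hydroxy-2-methylhept-2-enal
Product: 12 (3R,5E)-3-[(1E,4E)-3,9-dihydroxy-4-methylnona-1,4-dien-1-yl]-3,7-dimethyloct-5-ene-1,7-diol (divinyl carbinol, about 1:1 mixture of C1 epimers)
Conditions: CrCl2 (6 equiv), NiCl2 (2 mol %), DMSO, rt
Reagents that add atoms: none
Why: Nozaki–Hiyama–Kishi coupling adds the vinylchromium reagent 1,2 to the enal with retention of the E-alkene and tolerates the free hydroxyls; C1 is formed without control and is sorted out in step 8.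

Step 8
Reactants: 12 divinyl carbinol (C1 epimers)
Product: 13 erythro epoxy tetraol, (3R,5E)-3-{(1E,3R)-3-hydroxy-3-[(2R,3R)-3-(4-hydroxybutyl)-2-methyloxiran-2-yl]prop-1-en-1-yl}-3,7-dimethyloct-5-ene-1,7-diol (1R,4R,10R,11R in the numbering above)
Conditions: Ti(Oi-Pr)4 (2.0 equiv), D-(−)-diisopropyl tartrate (2.4 equiv), t-BuOOH (0.55 equiv), 4 Å MS, CH2Cl2, −20 °C
Reagents that add atoms: tert-butyl hydroperoxide, CC(C)(C)OO
Why: Sharpless kinetic-resolution epoxidation, in which the 1R epimer is the matched partner of the D-(−)-tartrate and is epoxidised at the trisubstituted C10=C11 alkene to the erythro oxirane with the target geometry at C10 and C11, while the 1S epimer is left behind and the tertiary allylic alcohol is inert.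

Step 9
Reactants: 13 erythro epoxy tetraol
Product: 14 erythro epoxy alcohol dialdehyde (13 with both CH2OH groups, C6 and the future formyl carbon, oxidised to CHO; 1R,4R,10R,11R)
Conditions: Cu(MeCN)4OTf (10 mol %), 2,2′-bipyridine (10 mol %), TEMPO (10 mol %), N-methylimidazole (20 mol %), air, MeCN, rt
Reagents that add atoms: none
Why: Stahl aerobic copper/TEMPO oxidation converts primary alcohols into aldehydes under near-neutral conditions and leaves the secondary C1 carbinol, the tertiary alcohol and the oxirane untouched.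

Step 10
Reactants: 14 erythro epoxy alcohol dialdehyde; 15 3-methylbut-2-enoic acid (senecioic acid)
Product: 16 threo senecioate dialdehyde (the 3-methylbut-2-enoate of the C1 epimer of 14; 1S,4R,10R,11S)
Conditions: PPh3 (3 equiv), i-PrO2CN=NCO2i-Pr (3 equiv), toluene, 0 °C → rt
Reagents that add atoms: none
Why: Mitsunobu esterification forms the C1–O ester bond by SN2 attack of senecioate on the alkoxyphosphonium ion, inverting C1 from R to S (the SN2′ position C3 is blocked by the quaternary C4, and the tertiary alcohol does not react).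

Step 11
Reactants: 16 threo senecioate dialdehyde
Product: 18 CNP0164725.2 (target), via macrocyclic β-hydroxy aldehyde 17 (not isolated)
Conditions: Bn2NH2+ CF3CO2− (30 mol %), toluene, 1 mM by syringe-pump addition, 60 °C
Reagents that add atoms: none
Why: Proposed new method: an amine-salt-catalysed macrocyclising aldol condensation to an 11-membered ring, in which the unhindered aldehyde forms the enamine at C7 and adds to the neopentyl-type C6 aldehyde (the competing enamine at C5 is flanked by the quaternary C4 and is slow), the reversible aldol step is drained by E1cB dehydration through the iminium ion to the thermodynamically favoured (E)-enal whose ring-cis geometry suits the ring, and the E-alkene and trans-oxirane stiffen the chain while high dilution suppresses oligomers; the closest known reactions are the Bn2NH2+ CF3CO2−-catalysed intramolecular aldol condensation of dialdehydes to five- to seven-membered cycloalkene carbaldehydes and base-mediated macrocyclic aldol condensations of diketones in musk synthesis.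

**Compound list**

1 | α-methyl-γ-butyrolactone (racemic) | CC1CCOC1=O | starting material
2 | allyl chloroformate | C=CCOC(=O)Cl | starting material
3 | allyl 3-methyl-2-oxotetrahydrofuran-3-carboxylate (racemic) | C=CCOC(=O)C1(C)CCOC1=O | intermediate
4 | (R)-3-allyl-3-methyldihydrofuran-2(3H)-one | O=C1OCC[C@@]1(C)CC=C | intermediate
5 | 2-methylbut-3-en-2-ol | CC(C)(O)C=C | starting material
6 | (R)-3-[(2E)-4-hydroxy-4-methylpent-2-en-1-yl]-3-methyldihydrofuran-2(3H)-one | O=C1OCC[C@@]1(C)C/C=C/C(C)(C)O | intermediate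
7 | (3R)-3-[(2E)-4-hydroxy-4-methylpent-2-en-1-yl]-3-methyltetrahydrofuran-2-ol (anomers) | OC1OCC[C@@]1(C)C/C=C/C(C)(C)O | intermediate
8 | (3R,5E)-3-[(E)-2-iodoethenyl]-3,7-dimethyloct-5-ene-1,7-diol | I/C=C/[C@](C)(C/C=C/C(C)(C)O)CCO | intermediate
9 | 2-hydroxytetrahydropyran | OC1CCCCO1 | starting material
10 | 2-(triphenylphosphoranylidene)propanal | CC(C=O)=P(c1ccccc1)(c1ccccc1)c1ccccc1 | starting material
11 | (2E)-7-hydroxy-2-methylhept-2-enal | O=C/C(C)=C/CCCCO | intermediate
12 | (3R,5E)-3-[(1E,4E)-3,9-dihydroxy-4-methylnona-1,4-dien-1-yl]-3,7-dimethyloct-5-ene-1,7-diol (C1 epimers, about 1:1) | OCCCC/C=C(\C)C(O)/C=C/[C@](C)(C/C=C/C(C)(C)O)CCO | intermediate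
13 | erythro epoxy tetraol (1R,4R,10R,11R) | OCCCC[C@H]1O[C@]1(C)[C@H](O)/C=C/[C@](C)(C/C=C/C(C)(C)O)CCO | intermediate
14 | erythro epoxy alcohol dialdehyde (1R,4R,10R,11R) | O=CCCC[C@H]1O[C@]1(C)[C@H](O)/C=C/[C@](C)(C/C=C/C(C)(C)O)CC=O | intermediate
15 | 3-methylbut-2-enoic acid | CC(C)=CC(=O)O | starting material
16 | threo senecioate dialdehyde (1S,4R,10R,11S) | O=CCCC[C@H]1O[C@]1(C)[C@@H](OC(=O)C=C(C)C)/C=C/[C@](C)(C/C=C/C(C)(C)O)CC=O | intermediate
17 | macrocyclic β-hydroxy aldehyde (C6 and C7 epimers; not isolated) | CC(C)=CC(=O)O[C@H]1/C=C/[C@](C)(C/C=C/C(C)(C)O)CC(O)C(C=O)CC[C@H]2O[C@]12C | intermediate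
18 | CNP0164725.2, (1S,2E,4R,6E,10R,11S)-10,11-epoxy-7-formyl-4-[(2E)-4-hydroxy-4-methylpent-2-en-1-yl]-4,11-dimethylcycloundeca-2,6-dien-1-yl 3-methylbut-2-enoate | CC(C)=CC(=O)O[C@H]1/C=C/[C@](C)(C/C=C/C(C)(C)O)C/C=C(/C=O)CC[C@H]2O[C@]12C | target

**Step count and risks**

Total steps: 11. Longest linear sequence: 10 (steps 1–5 and 7–11).

Most likely to fail:

Step 11 (the proposed macrocyclising aldol condensation; medium-ring closure may lose to oligomers or to the regioisomeric condensation). The fallback is a known intramolecular Horner–Wadsworth–Emmons closure; it sets out from 8 and comes back to the route at 18. Triethyl phosphonoacetate is alkylated with 4-bromobut-1-ene (NaH, DMSO) to triethyl 2-phosphonohex-5-enoate F6, and cross-metathesis with methacrolein (second-generation Grubbs catalyst) gives ethyl (5E)-2-(diethoxyphosphoryl)-6-methyl-7-oxohept-5-enoate F7. Nozaki–Hiyama–Kishi coupling of 8 with F7 gives the phosphonate divinyl carbinol F8 (C1 epimers), and the same Ti/D-(−)-tartrate resolution gives the erythro phosphonate epoxy alcohol F9. Copper/TEMPO oxidation of its single primary alcohol gives the phosphonate aldehyde F10. LiCl and i-Pr2NEt in MeCN at high dilution close the ring to the macrocyclic ethyl (E)-enoate with free 1R hydroxyl F11. i-Bu2AlH reduces the ester to the macrocyclic allylic diol F12, and PhI(OAc)2/TEMPO oxidises only the primary allylic alcohol to the macrocyclic enal 1R-alcohol F13. Mitsunobu esterification of F13 with 15 then gives 18.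

Step 10 (Mitsunobu inversion at a hindered allylic carbinol beside a fully substituted oxirane carbon, with a weakly acidic acid). The fallback replaces substitution by a redox inversion and an acylation with retention; it sets out from 13 and comes back at 16. MnO2 oxidises only the allylic C1 carbinol of 13 to the epoxy enone triol F3. Corey–Bakshi–Shibata reduction (oxazaborolidine enantiomer selected to give the 1S carbinol) gives the threo epoxy tetraol F4. Copper/TEMPO aerobic oxidation gives the threo epoxy alcohol dialdehyde F5, and Steglich esterification with 15 (DCC, DMAP) gives 16.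

Step 2 (the enantioselectivity of decarboxylative allylation is less secure for a simple lactone enolate than for ketones or lactams). The fallback is a resolution; it sets out from 1 and comes back at 4. Alkylation of 1 with allyl bromide (LiN(i-Pr)2, THF) gives racemic 3-allyl-3-methyldihydrofuran-2(3H)-one F1. AlMe3-mediated aminolysis with (S)-1-phenylethylamine gives two hydroxy amides that are separated by chromatography or crystallisation; the one with the R quaternary centre is (R)-2-(2-hydroxyethyl)-2-methyl-N-[(S)-1-phenylethyl]pent-4-enamide F2. Heating F2 with aqueous H2SO4 in dioxane relactonises it to 4.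

**Further compounds**

F1 | step 2 | racemic 3-allyl-3-methyldihydrofuran-2(3H)-one | C=CCC1(C)CCOC1=O
F2 | step 2 | (R)-2-(2-hydroxyethyl)-2-methyl-N-[(S)-1-phenylethyl]pent-4-enamide | C=CC[C@](C)(CCO)C(=O)N[C@@H](C)c1ccccc1
F3 | step 10 | epoxy enone triol (C1 ketone of 13) | OCCCC[C@H]1O[C@]1(C)C(=O)/C=C/[C@](C)(C/C=C/C(C)(C)O)CCO
F4 | step 10 | threo epoxy tetraol (C1 epimer of 13, 1S) | OCCCC[C@H]1O[C@]1(C)[C@@H](O)/C=C/[C@](C)(C/C=C/C(C)(C)O)CCO
F5 | step 10 | threo epoxy alcohol dialdehyde (C1 epimer of 14, 1S) | O=CCCC[C@H]1O[C@]1(C)[C@@H](O)/C=C/[C@](C)(C/C=C/C(C)(C)O)CC=O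
F6 | step 11 | triethyl 2-phosphonohex-5-enoate | CCOC(=O)C(CCC=C)P(=O)(OCC)OCC
F7 | step 11 | ethyl (5E)-2-(diethoxyphosphoryl)-6-methyl-7-oxohept-5-enoate | CCOC(=O)C(CC/C=C(\C)C=O)P(=O)(OCC)OCC
F8 | step 11 | phosphonate divinyl carbinol (C1 epimers) | CCOC(=O)C(CC/C=C(\C)C(O)/C=C/[C@](C)(C/C=C/C(C)(C)O)CCO)P(=O)(OCC)OCC
F9 | step 11 | erythro phosphonate epoxy alcohol (1R) | CCOC(=O)C(CC[C@H]1O[C@]1(C)[C@H](O)/C=C/[C@](C)(C/C=C/C(C)(C)O)CCO)P(=O)(OCC)OCC
F10 | step 11 | phosphonate aldehyde (C6 aldehyde of F9) | CCOC(=O)C(CC[C@H]1O[C@]1(C)[C@H](O)/C=C/[C@](C)(C/C=C/C(C)(C)O)CC=O)P(=O)(OCC)OCC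
F11 | step 11 | macrocyclic ethyl (E)-enoate with free 1R hydroxyl | O[C@@H]1/C=C/[C@](C)(C/C=C/C(C)(C)O)C/C=C(/C(=O)OCC)CC[C@H]2O[C@]12C
F12 | step 11 | macrocyclic allylic diol (C7 hydroxymethyl, 1R hydroxyl) | O[C@@H]1/C=C/[C@](C)(C/C=C/C(C)(C)O)C/C=C(/CO)CC[C@H]2O[C@]12C
F13 | step 11 | macrocyclic enal 1R-alcohol (C1 epimer of the deacylated target) | O[C@@H]1/C=C/[C@](C)(C/C=C/C(C)(C)O)C/C=C(/C=O)CC[C@H]2O[C@]12C
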